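## Plan

1. Unit 1 is the 3-linked 5-hydroxy-7-methoxy-2-(4-methoxyphenyl)chromen-4-one and unit 2 the 6-linked apigenin. After the protecting groups, ring C of unit 2 is cut at C4a–C4, C4–C3 and O1–C2, giving an iodophenol, CO and an arylalkyne.
2. Ring A of unit 2 is cut at C7–C8, C8a–C4a and C6–C7 into a 3-benzyloxycyclobutenone bearing unit 1 on C4 and a silyloxyethyne. The four-membered ring is cut into the flavon-3-ylketene and benzyloxyethyne, and ring C of unit 1 at C2–C3 and O1–C2.
3. Enabling feature: ring A of unit 2 is a phloroglucinol ring with C6 bonded to C3 of unit 1 and oxygen on C5, C7 and C8a. One ketene carbonyl and two ynol ether oxygens build this 1,3,5-pattern and deliver the oxygens as OH, OBn and OSi(iPr)3, so the C8a oxygen can later be freed alone.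
4. Forward order: ring C of unit 1 (Baker–Venkataraman, cyclodehydration), the cyclobutenone ([2+2]), ring A of unit 2 (benzannulation), ring C of unit 2 (carbonylative annulation), global deprotection. Ring A of unit 1 and both rings B are bought.
5. Stereochemistry: the target has no stereocentre. The one sp3 centre of the cyclobutenone is racemic and vanishes on aromatisation.

Key step: step 9

Assumption: the structure fixes no configuration about the hindered C3–C6 biaryl axis, so the axis is left uncontrolled and all biaryl compounds are racemic in that respect.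

## Route

Step 1
Reactants: 1 3,5-dimethoxyphenol; 2 methyl 4-chloro-4-oxobutanoate
Product: 3 methyl 4-(2-hydroxy-4,6-dimethoxyphenyl)-4-oxobutanoate
Conditions: AlCl3 (3 equiv), CH2Cl2, 0 °C → reflux; aq HCl
Reagents that add atoms: none
Why: Friedel–Crafts acylation (with the O-acylation/Fries pathway feeding the same product) of a doubly activated ring, in which aluminium chelation between phenolate and new ketone favours the position ortho to the hydroxyl, as is usual for 2-hydroxy-4,6-dimethoxyphenyl ketones.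

Step 2
Reactants: 3 methyl 4-(2-hydroxy-4,6-dimethoxyphenyl)-4-oxobutanoate; 4 4-methoxybenzoyl chloride
Product: 5 methyl 4-[2,4-dimethoxy-6-(4-methoxybenzoyloxy)phenyl]-4-oxobutanoate
Conditions: Et3N, DMAP (cat.), CH2Cl2, 0 °C → rt
Reagents that add atoms: none
Why: DMAP-catalysed O-acylation of the hydrogen-bonded phenol is routine and places the aroyl group for intramolecular transfer.

Step 3
Reactants: 5 methyl 4-[2,4-dimethoxy-6-(4-methoxybenzoyloxy)phenyl]-4-oxobutanoate
Product: 7 methyl [5,7-dimethoxy-2-(4-methoxyphenyl)-4-oxochromen-3-yl]acetate, via 1,3-diketone 6 (not isolated)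
Conditions: LiN(SiMe3)2 (2.2 equiv), THF, −78 → 0 °C; 1 M HCl; crude in AcOH, H2SO4 (cat.), 90 °C
Reagents that add atoms: none
Why: Baker–Venkataraman rearrangement, in which the ketone α-methylene (more acidic than the ester α-methylene) is enolised and takes the aroyl group through a six-membered transition state, followed by acid cyclodehydration of 6 that closes ring C of unit 1 by phenol attack on the aroyl carbonyl.

Step 4
Reactants: 7 methyl [5,7-dimethoxy-2-(4-methoxyphenyl)-4-oxochromen-3-yl]acetate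
Product: 8 [5,7-dimethoxy-2-(4-methoxyphenyl)-4-oxochromen-3-yl]acetic acid
Conditions: LiOH, THF/H2O, rt; 1 M HCl
Reagents that add atoms: lithium hydroxide, [Li+].[OH-]
Why: Saponification of an unhindered methyl ester, which the donor-rich 2,3-disubstituted pyranone should survive at room temperature, any ring-opened diketone reclosing on acidification.

Step 5
Reactants: 9 benzyl alcohol; 10 trichloroethylene
Product: 12 (benzyloxy)ethyne, via dichlorovinyl ether 11 (not isolated)
Conditions: KH, THF, 0 °C; 10, −50 °C → rt; n-BuLi (2.2 equiv), −78 → −40 °C; H2O, −78 °C; kept cold and used at once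
Reagents that add atoms: none
Why: The trichloroethylene route to ynol ethers, in which the potassium alkoxide gives 11 and n-BuLi then eliminates HCl and exchanges the remaining chlorine for lithium before protonation; the product must stay at or below room temperature because benzyl alkynyl ethers undergo [3,3] sigmatropic rearrangement near 60 °C.

Step 6
Reactants: 8 [5,7-dimethoxy-2-(4-methoxyphenyl)-4-oxochromen-3-yl]acetic acid; 12 (benzyloxy)ethyne
Product: 15 (±)-3-(benzyloxy)-4-[5,7-dimethoxy-2-(4-methoxyphenyl)-4-oxochromen-3-yl]cyclobut-2-en-1-one, via acid chloride 13 (not isolated), via ketene 14 (not isolated)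
Conditions: (COCl)2, DMF (cat.), CH2Cl2, 0 °C → rt, evaporate; 12 (3 equiv), Et3N (slow addition), CH2Cl2, 0 °C → rt
Reagents that add atoms: none
Why: Dehydrochlorination of 13 gives ketene 14, which undergoes the ketene–ynol ether [2+2] cycloaddition known for 3-alkoxycyclobutenones, the CH terminus of 12 bonding to the ketene carbonyl carbon; slow amine addition into excess 12 holds dimerisation down, and the new C4 centre is racemic and is erased in step 9.

Step 7
Reactants: 16 ethynyl(trimethyl)silane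
Product: 18 triisopropyl{[(trimethylsilyl)ethynyl]oxy}silane, via lithium ynolate 17 (not isolated)
Conditions: n-BuLi, THF, −78 °C; t-BuOOH/LiN(SiMe3)2 (premixed, −78 °C), → 0 °C; iPr3SiOTf, −78 → 0 °C
Reagents that add atoms: tert-butyl hydroperoxide, CC(C)(C)OO; triisopropylsilyl trifluoromethanesulfonate, CC(C)[Si](C(C)C)(C(C)C)OS(=O)(=O)C(F)(F)F
Why: Oxygenation of a lithium acetylide with lithium tert-butyl peroxide followed by O-silylation is the standard access to 1-siloxyalkynes, and the bulky silyl triflate should silylate the silyl-stabilised ynolate 17 on oxygen and not on carbon.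

Step 8
Reactants: 18 triisopropyl{[(trimethylsilyl)ethynyl]oxy}silane
Product: 19 (triisopropylsilyloxy)ethyne
Conditions: K2CO3 (cat.), MeOH/THF, 0 °C, short contact; pentane extraction
Reagents that add atoms: none
Why: Base-catalysed protiodesilylation of an alkynyl–SiMe3 bond should be much faster than attack on the hindered O–Si(iPr)3 group, and the basic medium avoids the C-protonation that destroys ynol ethers.

Step 9
Reactants: 15 (±)-3-(benzyloxy)-4-[5,7-dimethoxy-2-(4-methoxyphenyl)-4-oxochromen-3-yl]cyclobut-2-en-1-one; 19 (triisopropylsilyloxy)ethyne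
Product: 24 3-[2-(benzyloxy)-6-hydroxy-4-(triisopropylsilyloxy)phenyl]-5,7-dimethoxy-2-(4-methoxyphenyl)chromen-4-one, via vinylketene 20 (not isolated), via 4-vinylcyclobutenone 21 (not isolated), via dienylketene 22 (not isolated), via cyclohexadienone 23 (not isolated)
Conditions: 19 (3 equiv), toluene, 110 °C, sealed tube, Ar
Reagents that add atoms: none
Why: Heat breaks the C1–C4 bond of 15 in a conrotatory four-electron electrocyclic opening, the chromenyl group turning outward, to give vinylketene 20. The CH terminus of 19, its nucleophilic end, attacks the carbonyl carbon of the ketene and the oxygen-bearing carbon closes on the ketene α-carbon ([2+2] cycloaddition), and the resulting 4-vinylcyclobutenone 21 opens again to dienylketene 22. Ring A of unit 2 closes by disrotatory six-electron electrocyclisation of 22, the ketene carbon bonding to the chromenyl-bearing terminus, and dienone 23 enolises to phenol 24; this is the Danheiser benzannulation, whose closest known form joins cyclobutenones and 1-siloxyalkynes to resorcinol monosilyl ethers. No stereocentre remains, because the sp3 centres of 15, 21 and 23 are all lost on aromatisation. The step needs a single orientation of the [2+2] addition, which the oxygen lone pair of 19 secures by polarising the triple bond, so the silyl ether lies opposite the biaryl carbon while the new hydroxyl and the benzyloxy group sit beside it. Interception of 20 must also be faster than its dimerisation and its acylation of 24, which the excess of unhindered terminal alkyne serves, and closure of 20 onto the chromone C2=C3 bond is a dead end because C2 is fully substituted and cannot aromatise.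

Step 10
Reactants: 24 3-[2-(benzyloxy)-6-hydroxy-4-(triisopropylsilyloxy)phenyl]-5,7-dimethoxy-2-(4-methoxyphenyl)chromen-4-one
Product: 25 3-[2,6-bis(benzyloxy)-4-(triisopropylsilyloxy)phenyl]-5,7-dimethoxy-2-(4-methoxyphenyl)chromen-4-one
Conditions: BnBr, K2CO3, acetone (dry), reflux
Reagents that add atoms: benzyl bromide, BrCc1ccccc1
Why: Williamson etherification under anhydrous carbonate leaves the aryl triisopropylsilyl ether intact and makes the two oxygens beside the biaryl bond identical.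

Step 11
Reactants: 25 3-[2,6-bis(benzyloxy)-4-(triisopropylsilyloxy)phenyl]-5,7-dimethoxy-2-(4-methoxyphenyl)chromen-4-one
Product: 26 3-[2,6-bis(benzyloxy)-4-hydroxyphenyl]-5,7-dimethoxy-2-(4-methoxyphenyl)chromen-4-one
Conditions: Bu4NF, AcOH, THF, 0 °C
Reagents that add atoms: none
Why: Fluoride-induced desilylation frees only the oxygen that will become O1 on C8a of unit 2, with acetic acid buffering the phenoxide.

Step 12
Reactants: 26 3-[2,6-bis(benzyloxy)-4-hydroxyphenyl]-5,7-dimethoxy-2-(4-methoxyphenyl)chromen-4-one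
Product: 27 3-[2,6-bis(benzyloxy)-4-hydroxy-3-iodophenyl]-5,7-dimethoxy-2-(4-methoxyphenyl)chromen-4-one
Conditions: NIS (1.0 equiv), MeCN/CH2Cl2, −20 → 0 °C, dark
Reagents that add atoms: N-iodosuccinimide, O=C1CCC(=O)N1I
Why: Electrophilic aromatic iodination ortho to a free phenol that is also activated by two benzyloxy groups; the two ortho sites are equivalent, this ring far outpaces the carbonyl-deactivated ring A of unit 1, and one equivalent at low temperature limits a second iodination.

Step 13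
Reactants: 27 3-[2,6-bis(benzyloxy)-4-hydroxy-3-iodophenyl]-5,7-dimethoxy-2-(4-methoxyphenyl)chromen-4-one; 28 1-(benzyloxy)-4-ethynylbenzene
Product: 31 5,7-bis(benzyloxy)-2-[4-(benzyloxy)phenyl]-6-[5,7-dimethoxy-2-(4-methoxyphenyl)-4-oxochromen-3-yl]chromen-4-one, via alkynone 29 (not isolated), via enaminone 30 (not isolated)
Conditions: PdCl2(PPh3)2 (5 mol %), CO (10 bar), Et2NH, 100 °C
Reagents that add atoms: carbon monoxide, [C-]#[O+]
Why: Carbonylative Sonogashira coupling and annulation of an o-iodophenol with a terminal alkyne, in which oxidative addition to zerovalent palladium, CO insertion and alkynylation give 29, diethylamine adds to give 30, and the phenol closes ring C of unit 2 in the 6-endo sense with loss of the amine, steering away from 5-exo aurone formation.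

Step 14
Reactants: 31 5,7-bis(benzyloxy)-2-[4-(benzyloxy)phenyl]-6-[5,7-dimethoxy-2-(4-methoxyphenyl)-4-oxochromen-3-yl]chromen-4-one
Product: 32 5,7-dihydroxy-6-[5-hydroxy-7-methoxy-2-(4-methoxyphenyl)-4-oxochromen-3-yl]-2-(4-hydroxyphenyl)chromen-4-one (CNP0273448.0)
Conditions: BCl3 (excess), C6HMe5, CH2Cl2, −78 °C → rt; H2O
Reagents that add atoms: none
Why: BCl3 cleaves aryl benzyl ethers with pentamethylbenzene as a non-basic benzyl cation trap and, by chelation to the C4 carbonyl, the peri 5-methoxy group of unit 1, whereas the unchelated 7- and 4'-methyl ethers are inert to this reagent.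

## Compound list

1 | 3,5-dimethoxyphenol | COc1cc(O)cc(OC)c1 | starting material
2 | methyl 4-chloro-4-oxobutanoate | COC(=O)CCC(Cl)=O | starting material
3 | methyl 4-(2-hydroxy-4,6-dimethoxyphenyl)-4-oxobutanoate | COC(=O)CCC(=O)c1c(O)cc(OC)cc1OC | intermediate
4 | 4-methoxybenzoyl chloride | COc1ccc(C(Cl)=O)cc1 | starting material
5 | methyl 4-[2,4-dimethoxy-6-(4-methoxybenzoyloxy)phenyl]-4-oxobutanoate | COC(=O)CCC(=O)c1c(OC(=O)c2ccc(OC)cc2)cc(OC)cc1OC | intermediate
6 | methyl 3-(2-hydroxy-4,6-dimethoxybenzoyl)-4-(4-methoxyphenyl)-4-oxobutanoate (racemic, enolisable) | COC(=O)CC(C(=O)c1ccc(OC)cc1)C(=O)c1c(O)cc(OC)cc1OC | intermediate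
7 | methyl [5,7-dimethoxy-2-(4-methoxyphenyl)-4-oxochromen-3-yl]acetate | COC(=O)Cc1c(-c2ccc(OC)cc2)oc2cc(OC)cc(OC)c2c1=O | intermediate
8 | [5,7-dimethoxy-2-(4-methoxyphenyl)-4-oxochromen-3-yl]acetic acid | OC(=O)Cc1c(-c2ccc(OC)cc2)oc2cc(OC)cc(OC)c2c1=O | intermediate
9 | benzyl alcohol | OCc1ccccc1 | starting material
10 | trichloroethylene | ClC=C(Cl)Cl | starting material
11 | benzyl (E)-1,2-dichlorovinyl ether | Cl/C=C(/Cl)OCc1ccccc1 | intermediate
12 | (benzyloxy)ethyne | C#COCc1ccccc1 | intermediate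
13 | [5,7-dimethoxy-2-(4-methoxyphenyl)-4-oxochromen-3-yl]acetyl chloride | O=C(Cl)Cc1c(-c2ccc(OC)cc2)oc2cc(OC)cc(OC)c2c1=O | intermediate
14 | 2-[5,7-dimethoxy-2-(4-methoxyphenyl)-4-oxochromen-3-yl]ethenone (ketene) | O=C=Cc1c(-c2ccc(OC)cc2)oc2cc(OC)cc(OC)c2c1=O | intermediate
15 | 3-(benzyloxy)-4-[5,7-dimethoxy-2-(4-methoxyphenyl)-4-oxochromen-3-yl]cyclobut-2-en-1-one (racemic, one enantiomer drawn) | O=C1C=C(OCc2ccccc2)[C@@H]1c1c(-c2ccc(OC)cc2)oc2cc(OC)cc(OC)c2c1=O | intermediate
16 | ethynyl(trimethyl)silane | C#C[Si](C)(C)C | starting material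
17 | lithium 2-(trimethylsilyl)ethynolate | [Li+].[O-]C#C[Si](C)(C)C | intermediate
18 | triisopropyl{[(trimethylsilyl)ethynyl]oxy}silane | C[Si](C)(C)C#CO[Si](C(C)C)(C(C)C)C(C)C | intermediate
19 | (triisopropylsilyloxy)ethyne | C#CO[Si](C(C)C)(C(C)C)C(C)C | intermediate
20 | 3-(benzyloxy)-4-[5,7-dimethoxy-2-(4-methoxyphenyl)-4-oxochromen-3-yl]buta-1,3-dien-1-one (chromenyl group trans to the ketene-bearing carbon) | O=C=C/C(OCc1ccccc1)=C/c1c(-c2ccc(OC)cc2)oc2cc(OC)cc(OC)c2c1=O | intermediate
21 | 4-{1-(benzyloxy)-2-[5,7-dimethoxy-2-(4-methoxyphenyl)-4-oxochromen-3-yl]ethenyl}-3-(triisopropylsilyloxy)cyclobut-2-en-1-one (racemic) | O=C1C=C(O[Si](C(C)C)(C(C)C)C(C)C)C1/C(OCc2ccccc2)=C/c2c(-c3ccc(OC)cc3)oc3cc(OC)cc(OC)c3c2=O | intermediate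
22 | 5-(benzyloxy)-6-[5,7-dimethoxy-2-(4-methoxyphenyl)-4-oxochromen-3-yl]-3-(triisopropylsilyloxy)hexa-1,3,5-trien-1-one (central double bond cis in the carbon chain) | O=C=C/C(O[Si](C(C)C)(C(C)C)C(C)C)=C\C(OCc1ccccc1)=C\c1c(-c2ccc(OC)cc2)oc2cc(OC)cc(OC)c2c1=O | intermediate
23 | 5-(benzyloxy)-6-[5,7-dimethoxy-2-(4-methoxyphenyl)-4-oxochromen-3-yl]-3-(triisopropylsilyloxy)cyclohexa-2,4-dien-1-one (racemic) | O=C1C=C(O[Si](C(C)C)(C(C)C)C(C)C)C=C(OCc2ccccc2)C1c1c(-c2ccc(OC)cc2)oc2cc(OC)cc(OC)c2c1=O | intermediate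
24 | 3-[2-(benzyloxy)-6-hydroxy-4-(triisopropylsilyloxy)phenyl]-5,7-dimethoxy-2-(4-methoxyphenyl)chromen-4-one | COc1ccc(-c2oc3cc(OC)cc(OC)c3c(=O)c2-c2c(O)cc(O[Si](C(C)C)(C(C)C)C(C)C)cc2OCc2ccccc2)cc1 | intermediate
25 | 3-[2,6-bis(benzyloxy)-4-(triisopropylsilyloxy)phenyl]-5,7-dimethoxy-2-(4-methoxyphenyl)chromen-4-one | COc1ccc(-c2oc3cc(OC)cc(OC)c3c(=O)c2-c2c(OCc3ccccc3)cc(O[Si](C(C)C)(C(C)C)C(C)C)cc2OCc2ccccc2)cc1 | intermediate
26 | 3-[2,6-bis(benzyloxy)-4-hydroxyphenyl]-5,7-dimethoxy-2-(4-methoxyphenyl)chromen-4-one | COc1ccc(-c2oc3cc(OC)cc(OC)c3c(=O)c2-c2c(OCc3ccccc3)cc(O)cc2OCc2ccccc2)cc1 | intermediate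
27 | 3-[2,6-bis(benzyloxy)-4-hydroxy-3-iodophenyl]-5,7-dimethoxy-2-(4-methoxyphenyl)chromen-4-one | COc1ccc(-c2oc3cc(OC)cc(OC)c3c(=O)c2-c2c(OCc3ccccc3)cc(O)c(I)c2OCc2ccccc2)cc1 | intermediate
28 | 1-(benzyloxy)-4-ethynylbenzene | C#Cc1ccc(OCc2ccccc2)cc1 | starting material
29 | 3-{2,6-bis(benzyloxy)-3-[3-(4-benzyloxyphenyl)prop-2-ynoyl]-4-hydroxyphenyl}-5,7-dimethoxy-2-(4-methoxyphenyl)chromen-4-one | COc1ccc(-c2oc3cc(OC)cc(OC)c3c(=O)c2-c2c(OCc3ccccc3)cc(O)c(C(=O)C#Cc3ccc(OCc4ccccc4)cc3)c2OCc2ccccc2)cc1 | intermediate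
30 | 3-{2,6-bis(benzyloxy)-3-[(E)-3-(4-benzyloxyphenyl)-3-(diethylamino)prop-2-enoyl]-4-hydroxyphenyl}-5,7-dimethoxy-2-(4-methoxyphenyl)chromen-4-one | COc1ccc(-c2oc3cc(OC)cc(OC)c3c(=O)c2-c2c(OCc3ccccc3)cc(O)c(C(=O)/C=C(/N(CC)CC)c3ccc(OCc4ccccc4)cc3)c2OCc2ccccc2)cc1 | intermediate
31 | 5,7-bis(benzyloxy)-2-[4-(benzyloxy)phenyl]-6-[5,7-dimethoxy-2-(4-methoxyphenyl)-4-oxochromen-3-yl]chromen-4-one | COc1ccc(-c2oc3cc(OC)cc(OC)c3c(=O)c2-c2c(OCc3ccccc3)cc3oc(-c4ccc(OCc5ccccc5)cc4)cc(=O)c3c2OCc2ccccc2)cc1 | intermediate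
32 | 5,7-dihydroxy-6-[5-hydroxy-7-methoxy-2-(4-methoxyphenyl)-4-oxochromen-3-yl]-2-(4-hydroxyphenyl)chromen-4-one | COc1ccc(-c2oc3cc(OC)cc(O)c3c(=O)c2-c2c(O)cc3oc(-c4ccc(O)cc4)cc(=O)c3c2O)cc1 | target

## Summary

Total step count: 14.
Longest linear sequence: 11 steps (1 → 3 → 5 → 7 → 8 → 15 → 24 → 25 → 26 → 27 → 31 → 32, i.e. steps 1–4, 6 and 9–14).

## Steps most likely to fail

**1. Step 9.** The vinylogous-ester character of 15 may push the first ring opening to temperatures at which 19 isomerises to the silylketene or oligomerises. Ketene 20 may also be consumed by dimerisation or by acylating the phenol already formed.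

The fallback sets out from acid chloride 13 and comes back at 24. It reaches the same vinylketene by a polar elimination in the cold, not by electrocyclic opening.
- 13 acylates potassium ethyl malonate (MgCl2, Et3N, MeCN) with loss of CO2 to give ethyl 4-[5,7-dimethoxy-2-(4-methoxyphenyl)-4-oxochromen-3-yl]-3-oxobutanoate F1.
- Acid-catalysed enol etherification with benzyl alcohol (TsOH, toluene, azeotropic removal of water) should give ethyl (E)-3-(benzyloxy)-4-[5,7-dimethoxy-2-(4-methoxyphenyl)-4-oxochromen-3-yl]but-2-enoate F2.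
- Saponification (LiOH) gives (E)-3-(benzyloxy)-4-[5,7-dimethoxy-2-(4-methoxyphenyl)-4-oxochromen-3-yl]but-2-enoic acid F3.
- Oxalyl chloride gives (E)-3-(benzyloxy)-4-[5,7-dimethoxy-2-(4-methoxyphenyl)-4-oxochromen-3-yl]but-2-enoyl chloride F4.
- Et3N then removes a γ-proton of F4 (1,4-dehydrochlorination) at 0 °C to room temperature in the presence of 19. Ketene 20 is thus formed cold and trapped as 21, which can be isolated and needs only gentle warming (toluene, 80 °C) to pass through 22 and 23 to 24.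

**2. Step 6.** The monosubstituted ketene 14 may dimerise or close by six-electron electrocyclisation onto the neighbouring anisyl ring. Ynol ether 12 may also decay by sigmatropic rearrangement before it is consumed.

The fallback sets out from 13 and comes back at 15. Acid chloride 13 is dehydrochlorinated (Et3N) in a large excess of commercial ethoxyethyne, which has no sigmatropic pathway and tolerates mild heating. This gives (±)-3-ethoxy-4-[5,7-dimethoxy-2-(4-methoxyphenyl)-4-oxochromen-3-yl]cyclobut-2-en-1-one F5. The alkoxy group is then exchanged at C3 by acid-catalysed addition–elimination with benzyl alcohol (TsOH cat., toluene, ethanol removed under reduced pressure), which leaves the position of the chromenyl group untouched and gives 15.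

**3. Step 8.** Methanol may add across the electron-rich triple bond, the O-silyl group may be lost during C-desilylation, and the small terminal ynol ether may be lost on isolation.

The fallback sets out from 18 and 15 and comes back at 27. It keeps the C-silyl group and uses it as the handle for iodine.
- 15 is heated with 18 under the conditions of step 9 to give 3-[6-(benzyloxy)-2-hydroxy-4-(triisopropylsilyloxy)-3-(trimethylsilyl)phenyl]-5,7-dimethoxy-2-(4-methoxyphenyl)chromen-4-one F6.
- Benzylation (BnBr, K2CO3, acetone) gives 3-[2,6-bis(benzyloxy)-4-(triisopropylsilyloxy)-3-(trimethylsilyl)phenyl]-5,7-dimethoxy-2-(4-methoxyphenyl)chromen-4-one F7.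
- Ipso-iododesilylation (ICl, CH2Cl2, −78 °C) gives 3-[2,6-bis(benzyloxy)-3-iodo-4-(triisopropylsilyloxy)phenyl]-5,7-dimethoxy-2-(4-methoxyphenyl)chromen-4-one F8.
- Bu4NF/AcOH then frees the phenol to give 27, which also makes step 12 unnecessary.

## Further compounds

F1 | step 9 | ethyl 4-[5,7-dimethoxy-2-(4-methoxyphenyl)-4-oxochromen-3-yl]-3-oxobutanoate | CCOC(=O)CC(=O)Cc1c(-c2ccc(OC)cc2)oc2cc(OC)cc(OC)c2c1=O
F2 | step 9 | ethyl (E)-3-(benzyloxy)-4-[5,7-dimethoxy-2-(4-methoxyphenyl)-4-oxochromen-3-yl]but-2-enoate | CCOC(=O)/C=C(/OCc1ccccc1)Cc1c(-c2ccc(OC)cc2)oc2cc(OC)cc(OC)c2c1=O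
F3 | step 9 | (E)-3-(benzyloxy)-4-[5,7-dimethoxy-2-(4-methoxyphenyl)-4-oxochromen-3-yl]but-2-enoic acid | OC(=O)/C=C(/OCc1ccccc1)Cc1c(-c2ccc(OC)cc2)oc2cc(OC)cc(OC)c2c1=O
F4 | step 9 | (E)-3-(benzyloxy)-4-[5,7-dimethoxy-2-(4-methoxyphenyl)-4-oxochromen-3-yl]but-2-enoyl chloride | ClC(=O)/C=C(/OCc1ccccc1)Cc1c(-c2ccc(OC)cc2)oc2cc(OC)cc(OC)c2c1=O
F5 | step 6 | 3-ethoxy-4-[5,7-dimethoxy-2-(4-methoxyphenyl)-4-oxochromen-3-yl]cyclobut-2-en-1-one (racemic, one enantiomer drawn) | O=C1C=C(OCC)[C@@H]1c1c(-c2ccc(OC)cc2)oc2cc(OC)cc(OC)c2c1=O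
F6 | step 8 | 3-[6-(benzyloxy)-2-hydroxy-4-(triisopropylsilyloxy)-3-(trimethylsilyl)phenyl]-5,7-dimethoxy-2-(4-methoxyphenyl)chromen-4-one | COc1ccc(-c2oc3cc(OC)cc(OC)c3c(=O)c2-c2c(O)c([Si](C)(C)C)c(O[Si](C(C)C)(C(C)C)C(C)C)cc2OCc2ccccc2)cc1
F7 | step 8 | 3-[2,6-bis(benzyloxy)-4-(triisopropylsilyloxy)-3-(trimethylsilyl)phenyl]-5,7-dimethoxy-2-(4-methoxyphenyl)chromen-4-one | COc1ccc(-c2oc3cc(OC)cc(OC)c3c(=O)c2-c2c(OCc3ccccc3)c([Si](C)(C)C)c(O[Si](C(C)C)(C(C)C)C(C)C)cc2OCc2ccccc2)cc1
F8 | step 8 | 3-[2,6-bis(benzyloxy)-3-iodo-4-(triisopropylsilyloxy)phenyl]-5,7-dimethoxy-2-(4-methoxyphenyl)chromen-4-one | COc1ccc(-c2oc3cc(OC)cc(OC)c3c(=O)c2-c2c(OCc3ccccc3)c(I)c(O[Si](C(C)C)(C(C)C)C(C)C)cc2OCc2ccccc2)cc1
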